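**Remark on the chemistry:** ring A receives its flavone locants only when iodine is placed on the benzannulation product. The plan iodinates beside the ethoxy carbon, so the ethoxy oxygen becomes O5 and the three ring bonds of the key step read C4a–C8a, C5–C6 and C8–C8a. After iodination beside the silyloxy carbon the same three bonds would read C8–C8a, C6–C7 and C4a–C8a, and both courses end in the same 6-substituted flavone. The commercial N-Boc derivative of (R)-pipecolic acid is taken as the starting material.

## Structural features

The target is a flavone: a 4H-chromen-4-one (ring A fused to the pyranone ring C) with an unsubstituted phenyl (ring B) on C2, hydroxyls on C5 and C7, and an (R)-1-methylpiperidin-2-yl group joined through C2' to C6. Ring A is a phloroglucinol nucleus (O5, O7, O1) in which five of six positions are substituted, only C8 carries hydrogen, and C6 sits between the two phenolic oxygens. The single stereocentre, C2', is benzylic and α to nitrogen and has no neighbouring stereocentre to relay from, so its absolute configuration must be brought in or created outright. The fragile element is the ortho,ortho'-dihydroxybenzylamine (Mannich-base) array, which can ionise at C2'–N to an ortho-quinone methide and racemise in hot acid or base. A 5,7-dihydroxyflavone can also exchange 6- and 8-substituents by ring opening and reclosure in strong acid (Wessely–Moser rearrangement), C8–H is nucleophilic towards formaldehyde, tert-butyl cation and iodonium, and the pyranone enone does not tolerate strong hydride donors. The real difficulty is to place a hindered, configurationally defined aminoalkyl group at C6 and not at C8. The key step exploits the fact that C6 lies between C5–O and C7–O with C8a–O para to it. A 2-substituted 3-silyloxycyclobutenone and an ynol ether deliver exactly this pattern, the cyclobutenone carbonyl becoming the only free hydroxyl (the future O1), so ring A can be grown around the intact stereocentre of (R)-pipecolic acid.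

## Logic of the disconnections

**22 to 21.** The O5–CH2 bond of an ethyl ether is restored. O5 is peri to the C4 carbonyl, so a chelated boron halide cleaves this ether at low temperature. Putting this last means the Mannich-base array with two free flanking hydroxyls exists only in the final flask. The forward step must stay cold enough that C2'–N does not ionise.

**21 to 20.** The O7–Si bond is restored. Silicon on O7 is what kept O7 from competing with O1 in the pyranone closure; once ring C exists it is no longer needed and fluoride removes it orthogonally. The demand is a buffered fluoride source so that no strongly basic phenoxide sits beside the benzylic amine.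

**20 to 18 (through 19).** The N–CH3 bond is cut and the carbamate restored. The Boc-to-methyl exchange is placed after ring C is closed, not before the iodination. At this stage ring A has no free hydroxyl and is attenuated by the C4 carbonyl, so the tert-butyl cation and formaldehyde do not attack C8, and no basic amine is present during iodination or carbonylation. The acid must leave the silyl ether in place and the hydride must leave the enone alone.

**18 to 15 and 16.** C4a–C4, C4–C3 and O1–C2 are cut, with one carbonyl carbon supplied as carbon monoxide. Rings B and C are removed in one operation and the problem reduces to an ortho-iodophenol. The forward step needs CO uptake before alkynylation and 6-endo closure. Because only the oxygen para to the piperidine is free, closure can only give the 6-substituted isomer.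

**15 to 14.** The C4a–I bond is cut. The free phenol directs iodine to its two ortho carbons. The demand is site selectivity, expected beside the ethoxy carbon on steric grounds and harmless if it leaks, since both sites converge.

**14 to 8 and 9.** C4a–C8a and C5–C6 (between the two components) and C8–C8a (ring closure) are cut. This takes the whole of ring A back to a four-carbon and a two-carbon unit and leaves the stereocentre on an sp2 carbon of a strained ring. The forward step needs the correct sense of ketene–alkyne union and neutral thermal conditions.

**8 to 6 (through 7).** Two C–H bonds are exchanged for C–Cl. This allows the ketene partner to be dichloroketene made in the flask in place of gaseous ketene. The reduction must spare the silyl enol ether.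

**6 to 5.** The two ring bonds made by a ketene–alkyne [2+2] are cut. The cyclobutenone reduces to a silyl ynol ether whose polarisation fixes the carbonyl beside the piperidine-bearing carbon.

**5 to 2 (through 3 and 4).** The alkyne carbon next to C2' is removed. One carbon is inserted between C2' and the former carboxyl carbon with 1,2-migration of C2', which turns an ester directly into an ynol ether in one flask. The demand is that addition to the ester outruns enolisation at C2'.

**2 to 1.** The O–CH3 bond is cut. The ester is formed by carboxylate alkylation, which never activates the carboxyl group and so cannot racemise C2'.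

## Other disconnections considered

**Alternative 1:** The aryl C6–C2' bond and the adjacent aryl C–O bond are cut, back to the aryne precursor 3-methoxy-5-(propan-2-yloxy)-2-(trimethylsilyl)phenyl triflate A2 and 1-methylpiperidin-2-one A3. In the forward step CsF releases the aryne from A2 and the lactam oxygen attacks the aryne carbon remote from the methoxy group. The aryl anion then closes on the iminium carbon to a benzoxete that reopens and tautomerises to the enamine 5-isopropoxy-3-methoxy-2-(1-methyl-1,4,5,6-tetrahydropyridin-2-yl)phenol A1. Hydrogenation would then give (R)-5-isopropoxy-3-methoxy-2-(1-methylpiperidin-2-yl)phenol A4.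
- In its favour: it is convergent, it makes the crowded aryl–C2' bond and places the carbon between two oxygens by the innate regiochemistry of a 3-alkoxyaryne, and it needs no strained intermediate. Up to the arylpiperidine it is equal or better in step economy.
- Against it here: the stereocentre is absent and must be created by enantioselective reduction of a cyclic N-methyl enamine whose 2,6-disubstituted aryl group is twisted out of conjugation, a case in which high selectivity cannot be assumed. The new hydroxyl is a flanking one, so O1 must later be freed from its isopropyl ether after the new hydroxyl is capped, with a basic amine present during O-alkylation. Insertion into a lactam carbonyl is also less secure than into a formamide.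
- Comparison: both plans settle the 6- versus 8-question by construction. This one is polar and stepwise where the chosen plan is pericyclic. The chosen plan is stronger on configuration, which it inherits, and weaker on the robustness of its intermediates. Overall step count would be similar.

**Alternative 2:** Ring C is cut at C4a–C4, C4–C3 and O1–C2, back to (R)-2-iodo-3,5-dimethoxy-4-(1-methylpiperidin-2-yl)phenol A6, 16 and carbon monoxide. The forward step over PdCl2(PPh3)2 in diethylamine would give (R)-5,7-dimethoxy-6-(1-methylpiperidin-2-yl)-2-phenyl-4H-chromen-4-one A5.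
- In its favour: this is the same transformation as step 7 of the chosen plan, so on that bond set the two are equal. It is better in two respects: the N-methyl group is already present, and the two identical methyl ethers make the phenol symmetric so that iodination is unambiguous.
- Against it here: as a key disconnection it solves only the easier half, because A6 still holds the stereocentre and the pentasubstituted ring A and needs one of the other strategies. The final double demethylation must be forcing enough for the O7 methyl ether, with the Mannich-base array exposed for longer. A free tertiary amine is also present during iodination.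
- Comparison: it is complementary to the chosen plan and not a competitor. The chosen plan adopts its ring C closure and supplies what it leaves open.

**Alternative 3:** The N1'–C2' bond (and C3'–H) is cut, back to the E-styrene O-benzoyl-N-{(4E)-5-[4-(benzyloxy)-2,6-dimethoxyphenyl]pent-4-en-1-yl}-N-methylhydroxylamine A8. In the forward step a monovalent copper hydride formed from Cu(OAc)2, DTBM-SEGPHOS and (EtO)2MeSiH would add across the styrene to a benzylic copper species, which the tethered N–O ester aminates to close the ring. The product would be (R)-2-[4-(benzyloxy)-2,6-dimethoxyphenyl]-1-methylpiperidine A7.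
- In its favour: ring, stereocentre and N-methyl group arise in one catalytic step. The benzyl/methyl pair is better than the ethyl/silyl pair of the chosen plan for unmasking O1, since hydrogenolysis leaves a symmetric phenol.
- Against it here: the alkene is a 2,6-dioxygenated styrene with a twisted aryl group and a shielded benzylic carbon. Hydrocupration by a bulky ligated copper hydride may be slow enough for direct N–O reduction to compete. Six-membered closure is less established than the intermolecular reaction, and the enantioselectivity on so hindered a styrene would have to be proven.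
- Comparison: step count would be similar or slightly lower. Configuration is catalyst-controlled here and inherited in the chosen plan. The mechanism is organometallic, not pericyclic. The chosen plan is preferred because neither configuration nor regiochemistry is in question, at the price of a sensitive cyclobutenone.

Key step: step 5

## Route

Step 1
Reactants: 1 (R)-1-(tert-butoxycarbonyl)piperidine-2-carboxylic acid
Product: 2 1-tert-butyl 2-methyl (R)-piperidine-1,2-dicarboxylate
Conditions: MeI, K2CO3, DMF, 23 °C
Reagents that add atoms: iodomethane, CI
Why: Carboxylate O-alkylation (SN2); the carboxyl group is never activated, so the α-stereocentre is not exposed to enolisation.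

Step 2
Reactants: 2 1-tert-butyl 2-methyl (R)-piperidine-1,2-dicarboxylate
Product: 5 tert-butyl (R)-2-[(triisopropylsilyloxy)ethynyl]piperidine-1-carboxylate, via lithium dibromoenolate 3 (not isolated), via lithium ynolate 4 (not isolated)
Conditions: CH2Br2, lithium 2,2,6,6-tetramethylpiperidide, THF, −78 °C; LiN(SiMe3)2, −78 → −20 °C; n-BuLi, −78 → 0 °C; iPr3SiCl, 0 °C
Reagents that add atoms: dibromomethane, BrCBr; chlorotri(propan-2-yl)silane, CC(C)[Si](Cl)(C(C)C)C(C)C
Why: Kowalski ynolate synthesis: LiCHBr2 adds to the ester at −78 °C faster than the ester is enolised, methoxide is lost and 3 forms; bromine–lithium exchange gives a carbenoid that rearranges by 1,2-shift of C2' with retention to ynolate 4. The bulky silyl chloride then reacts at oxygen and not at carbon.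

Step 3
Reactants: 5 tert-butyl (R)-2-[(triisopropylsilyloxy)ethynyl]piperidine-1-carboxylate
Product: 6 tert-butyl (R)-2-[3,3-dichloro-4-oxo-2-(triisopropylsilyloxy)cyclobut-1-en-1-yl]piperidine-1-carboxylate
Conditions: Cl2CHCOCl, Et3N, Et2O, 0 → 23 °C
Reagents that add atoms: dichloroacetyl chloride, O=C(Cl)C(Cl)Cl
Why: Ketene–alkyne [2+2] cycloaddition with dichloroketene generated in the flask; the nucleophilic carbon of the silyl ynol ether (the one bearing the piperidine) bonds to the ketene carbonyl carbon, which puts C=O beside the piperidine-bearing carbon and CCl2 beside the silyloxy carbon.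

Step 4
Reactants: 6 tert-butyl (R)-2-[3,3-dichloro-4-oxo-2-(triisopropylsilyloxy)cyclobut-1-en-1-yl]piperidine-1-carboxylate
Product: 8 tert-butyl (R)-2-[4-oxo-2-(triisopropylsilyloxy)cyclobut-1-en-1-yl]piperidine-1-carboxylate, via monochlorocyclobutenone 7 (not isolated)
Conditions: Zn dust, AcOH, TMEDA, EtOH, 0 °C
Reagents that add atoms: none
Why: Stepwise reductive dechlorination of an α,α-dichloroketone by zinc with protonation; the amine-buffered, cold medium is chosen so that the triisopropylsilyl enol ether is not solvolysed.

Step 5
Reactants: 8 tert-butyl (R)-2-[4-oxo-2-(triisopropylsilyloxy)cyclobut-1-en-1-yl]piperidine-1-carboxylate; 9 ethoxyacetylene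
Product: 14 tert-butyl (R)-2-[2-ethoxy-4-hydroxy-6-(triisopropylsilyloxy)phenyl]piperidine-1-carboxylate, via vinylketene 10 (not isolated), via vinylcyclobutenone 11 (not isolated), via dienylketene 12 (not isolated), via cyclohexadienone 13 (not isolated)
Conditions: ethoxyacetylene 9 (4 equiv), toluene, sealed tube, 85 °C
Reagents that add atoms: none
Why: Danheiser benzannulation, the closest known reaction type being the union of cyclobutenones with alkoxy- and silyloxyalkynes to give resorcinol monoethers. Heat opens 8 by conrotatory 4π-electrocyclic cleavage of its C(=O)–CH2 bond to vinylketene 10; the ketene C=C adds to 9 in a [2+2] cycloaddition in which the unsubstituted carbon of the ynol ether bonds to the ketene carbonyl carbon (C4a–C8a) and the ethoxy-bearing carbon to the ketene α-carbon (C5–C6), giving 11; 11 opens again to the (E)-dienylketene 12, ring A closes by thermal disrotatory 6π-electrocyclisation between the ketene carbon and the terminal CH2 (C8–C8a), and 13 tautomerises to the phenol. Three σ-bonds are thus made in the cascade, but the last one restores the bond that the first opening broke, so the net skeletal gain over 8 is two C–C bonds and one ring. The selectivity needed, piperidine between the two ethers and the free hydroxyl para to it, is secured by the polarisation of the ynol ether, whose β-carbon is the nucleophile. The second ring opening is reversible, so only the isomer with the silyloxyvinyl group turned towards the ketene is drained by cyclisation. No stereocentre is created, since the quaternary carbon of 11 is lost again, and C2' is neither deprotonated nor ionised under neutral thermolysis, so the (R) configuration is carried through. Excess 9 and a moderate temperature are chosen so that capture of 10 by the alkyne outruns capture by the carbamate oxygen or by the product phenol, and so that 9 does not fragment.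

Step 6
Reactants: 14 tert-butyl (R)-2-[2-ethoxy-4-hydroxy-6-(triisopropylsilyloxy)phenyl]piperidine-1-carboxylate
Product: 15 tert-butyl (R)-2-[2-ethoxy-4-hydroxy-3-iodo-6-(triisopropylsilyloxy)phenyl]piperidine-1-carboxylate
Conditions: N-iodosuccinimide (1.0 equiv), MeCN, −20 → 0 °C
Reagents that add atoms: N-iodosuccinimide, O=C1CCC(=O)N1I
Why: Electrophilic aromatic iodination ortho to the free phenol; the ortho carbon beside the ethoxy carbon should be the less shielded one, because the triisopropylsilyl group is kept away from the piperidine side and lies over its other neighbour. Iodination at the other ortho carbon would lead through the same operations to the same flavone.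

Step 7
Reactants: 15 tert-butyl (R)-2-[2-ethoxy-4-hydroxy-3-iodo-6-(triisopropylsilyloxy)phenyl]piperidine-1-carboxylate; 16 phenylacetylene
Product: 18 tert-butyl (R)-2-[5-ethoxy-4-oxo-2-phenyl-7-(triisopropylsilyloxy)-4H-chromen-6-yl]piperidine-1-carboxylate, via ynone 17 (not isolated)
Conditions: PdCl2(PPh3)2 (5 mol %), CO (1 atm), Et2NH, DMF, 60 °C
Reagents that add atoms: carbon monoxide, [C-]#[O+]
Why: Carbonylative Sonogashira-type coupling and annulation: zerovalent palladium inserts into the C–I bond, CO inserts, and the acylpalladium couples with the alkyne to ynone 17, which closes by amine-promoted 6-endo conjugate addition of the phenol oxygen. Only the oxygen para to the piperidine is free, so ring C can fuse only in the sense that makes the piperidine a C6 substituent.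

Step 8
Reactants: 18 tert-butyl (R)-2-[5-ethoxy-4-oxo-2-phenyl-7-(triisopropylsilyloxy)-4H-chromen-6-yl]piperidine-1-carboxylate
Product: 20 (R)-5-ethoxy-6-(1-methylpiperidin-2-yl)-2-phenyl-7-(triisopropylsilyloxy)-4H-chromen-4-one, via secondary amine 19 (not isolated)
Conditions: CF3CO2H, anisole, CH2Cl2, 0 → 23 °C; evaporate; aq. HCHO, NaBH(OAc)3, ClCH2CH2Cl, 23 °C
Reagents that add atoms: formaldehyde, C=O
Why: Acidolysis of the Boc group with anisole as cation trap, then Borch-type reductive methylation of amine 19. The iminium is exocyclic, so C2' is untouched; ring A is fully O-protected and attenuated by the C4 carbonyl, so it should not react with formaldehyde; the triacetoxyborohydride leaves the enone alone.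

Step 9
Reactants: 20 (R)-5-ethoxy-6-(1-methylpiperidin-2-yl)-2-phenyl-7-(triisopropylsilyloxy)-4H-chromen-4-one
Product: 21 (R)-5-ethoxy-7-hydroxy-6-(1-methylpiperidin-2-yl)-2-phenyl-4H-chromen-4-one
Conditions: n-Bu4NF, AcOH, THF, 0 °C
Reagents that add atoms: none
Why: Fluoride cleavage of the aryl silyl ether, driven by the Si–F bond; acetic acid buffers the phenoxide so that no strong base sits beside the benzylic amine.

Step 10
Reactants: 21 (R)-5-ethoxy-7-hydroxy-6-(1-methylpiperidin-2-yl)-2-phenyl-4H-chromen-4-one
Product: 22 (R)-5,7-dihydroxy-6-(1-methylpiperidin-2-yl)-2-phenyl-4H-chromen-4-one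
Conditions: BBr3 (4 equiv), CH2Cl2, −78 → 0 °C; MeOH; aq. NaHCO3
Reagents that add atoms: none
Why: Lewis-acid ether cleavage: boron chelated between O5 and the C4 carbonyl activates the ethyl group for bromide attack at low temperature. Under these cold conditions the C2'–N bond should not ionise, so the configuration is kept.

## Compound list

1 | (R)-1-(tert-butoxycarbonyl)piperidine-2-carboxylic acid | CC(C)(C)OC(=O)N1CCCC[C@@H]1C(=O)O | starting material
2 | 1-tert-butyl 2-methyl (R)-piperidine-1,2-dicarboxylate | CC(C)(C)OC(=O)N1CCCC[C@@H]1C(=O)OC | intermediate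
3 | lithium (R)-2,2-dibromo-1-[1-(tert-butoxycarbonyl)piperidin-2-yl]ethen-1-olate | CC(C)(C)OC(=O)N1CCCC[C@@H]1C([O-])=C(Br)Br.[Li+] | intermediate (not isolated)
4 | lithium (R)-2-[1-(tert-butoxycarbonyl)piperidin-2-yl]ethyn-1-olate | CC(C)(C)OC(=O)N1CCCC[C@@H]1C#C[O-].[Li+] | intermediate (not isolated)
5 | tert-butyl (R)-2-[(triisopropylsilyloxy)ethynyl]piperidine-1-carboxylate | CC(C)(C)OC(=O)N1CCCC[C@@H]1C#CO[Si](C(C)C)(C(C)C)C(C)C | intermediate
6 | tert-butyl (R)-2-[3,3-dichloro-4-oxo-2-(triisopropylsilyloxy)cyclobut-1-en-1-yl]piperidine-1-carboxylate | CC(C)(C)OC(=O)N1CCCC[C@@H]1C1=C(O[Si](C(C)C)(C(C)C)C(C)C)C(Cl)(Cl)C1=O | intermediate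
7 | tert-butyl (2R)-2-[3-chloro-4-oxo-2-(triisopropylsilyloxy)cyclobut-1-en-1-yl]piperidine-1-carboxylate (either configuration at the chlorine-bearing carbon) | CC(C)(C)OC(=O)N1CCCC[C@@H]1C1=C(O[Si](C(C)C)(C(C)C)C(C)C)C(Cl)C1=O | intermediate (not isolated)
8 | tert-butyl (R)-2-[4-oxo-2-(triisopropylsilyloxy)cyclobut-1-en-1-yl]piperidine-1-carboxylate | CC(C)(C)OC(=O)N1CCCC[C@@H]1C1=C(O[Si](C(C)C)(C(C)C)C(C)C)CC1=O | intermediate
9 | ethoxyacetylene | CCOC#C | starting material
10 | tert-butyl (R)-2-[1-oxo-3-(triisopropylsilyloxy)buta-1,3-dien-2-yl]piperidine-1-carboxylate | CC(C)(C)OC(=O)N1CCCC[C@@H]1C(=C=O)C(=C)O[Si](C(C)C)(C(C)C)C(C)C | intermediate (not isolated)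
11 | tert-butyl (2R)-2-{2-ethoxy-4-oxo-1-[1-(triisopropylsilyloxy)ethenyl]cyclobut-2-en-1-yl}piperidine-1-carboxylate (either configuration at the quaternary ring carbon) | CC(C)(C)OC(=O)N1CCCC[C@@H]1C1(C(=C)O[Si](C(C)C)(C(C)C)C(C)C)C(OCC)=CC1=O | intermediate (not isolated)
12 | tert-butyl (R)-2-[(3E)-3-ethoxy-1-oxo-5-(triisopropylsilyloxy)hexa-1,3,5-trien-4-yl]piperidine-1-carboxylate | CC(C)(C)OC(=O)N1CCCC[C@@H]1/C(C(=C)O[Si](C(C)C)(C(C)C)C(C)C)=C(OCC)/C=C=O | intermediate (not isolated)
13 | tert-butyl (R)-2-[6-ethoxy-4-oxo-2-(triisopropylsilyloxy)cyclohexa-1,5-dien-1-yl]piperidine-1-carboxylate | CC(C)(C)OC(=O)N1CCCC[C@@H]1C1=C(O[Si](C(C)C)(C(C)C)C(C)C)CC(=O)C=C1OCC | intermediate (not isolated)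
14 | tert-butyl (R)-2-[2-ethoxy-4-hydroxy-6-(triisopropylsilyloxy)phenyl]piperidine-1-carboxylate | CC(C)(C)OC(=O)N1CCCC[C@@H]1c1c(OCC)cc(O)cc1O[Si](C(C)C)(C(C)C)C(C)C | intermediate
15 | tert-butyl (R)-2-[2-ethoxy-4-hydroxy-3-iodo-6-(triisopropylsilyloxy)phenyl]piperidine-1-carboxylate | CC(C)(C)OC(=O)N1CCCC[C@@H]1c1c(OCC)c(I)c(O)cc1O[Si](C(C)C)(C(C)C)C(C)C | intermediate
16 | phenylacetylene | C#Cc1ccccc1 | starting material
17 | tert-butyl (R)-2-[2-ethoxy-4-hydroxy-3-(3-phenylprop-2-ynoyl)-6-(triisopropylsilyloxy)phenyl]piperidine-1-carboxylate | CC(C)(C)OC(=O)N1CCCC[C@@H]1c1c(OCC)c(C(=O)C#Cc2ccccc2)c(O)cc1O[Si](C(C)C)(C(C)C)C(C)C | intermediate (not isolated)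
18 | tert-butyl (R)-2-[5-ethoxy-4-oxo-2-phenyl-7-(triisopropylsilyloxy)-4H-chromen-6-yl]piperidine-1-carboxylate | CC(C)(C)OC(=O)N1CCCC[C@@H]1c1c(O[Si](C(C)C)(C(C)C)C(C)C)cc2oc(-c3ccccc3)cc(=O)c2c1OCC | intermediate
19 | (R)-5-ethoxy-2-phenyl-6-(piperidin-2-yl)-7-(triisopropylsilyloxy)-4H-chromen-4-one (handled as its trifluoroacetate salt) | N1CCCC[C@@H]1c1c(O[Si](C(C)C)(C(C)C)C(C)C)cc2oc(-c3ccccc3)cc(=O)c2c1OCC | intermediate (not isolated)
20 | (R)-5-ethoxy-6-(1-methylpiperidin-2-yl)-2-phenyl-7-(triisopropylsilyloxy)-4H-chromen-4-one | CN1CCCC[C@@H]1c1c(O[Si](C(C)C)(C(C)C)C(C)C)cc2oc(-c3ccccc3)cc(=O)c2c1OCC | intermediate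
21 | (R)-5-ethoxy-7-hydroxy-6-(1-methylpiperidin-2-yl)-2-phenyl-4H-chromen-4-one | CN1CCCC[C@@H]1c1c(O)cc2oc(-c3ccccc3)cc(=O)c2c1OCC | intermediate
22 | (R)-5,7-dihydroxy-6-(1-methylpiperidin-2-yl)-2-phenyl-4H-chromen-4-one | CN1CCCC[C@@H]1c1c(O)cc2oc(-c3ccccc3)cc(=O)c2c1O | target

## Step count and least certain steps

Total step count: 10. Longest linear sequence: 10 steps (1 to 22); 9 and 16 enter as purchased inputs.

**Step 5 (key step).** The most likely failure is slow electrocyclic opening of the donor-stabilised cyclobutenone (a vinylogous silyl ester) at temperatures the ynol ether tolerates, since 9 fragments to ketene and ethene above about 100 °C. Capture of the vinylketene by the carbamate oxygen with loss of isobutene, or by the product phenol, could also divert material. A first adjustment within the same plan would be photochemical opening at 20 °C followed by gentle warming. The fallback that changes the approach sets out from 5 and rejoins at 14, and runs the same benzannulation with the roles exchanged, so that the heat-sensitive alkyne and the carbamate-bearing ketene are both avoided. Cyclobutane-1,3-dione and benzyl alcohol (TsOH, benzene, water separator) would give 3-(benzyloxy)cyclobut-2-en-1-one F1. Heating F1 with 5 in toluene at 110–140 °C should give tert-butyl (R)-2-[4-(benzyloxy)-2-hydroxy-6-(triisopropylsilyloxy)phenyl]piperidine-1-carboxylate F2, in which the piperidine again lies between two oxygens but the new hydroxyl is a flanking one. Ethylation of that hydroxyl (EtI, K2CO3, DMF) would give tert-butyl (R)-2-[4-(benzyloxy)-2-ethoxy-6-(triisopropylsilyloxy)phenyl]piperidine-1-carboxylate F3, and hydrogenolysis (H2, Pd/C, EtOAc) would return 14. This fallback still relies on thermal opening of an alkoxycyclobutenone, but both partners can be heated harder.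

**Step 2.** Enolisation of the ester at C2' by the amide base could compete with addition of LiCHBr2 and erode the configuration. Butyllithium could also attack the carbamate on warming, and silylation could occur at carbon. The fallback sets out from 2 and rejoins at 5. Reduction with (i-Bu)2AlH at −78 °C would give tert-butyl (R)-2-formylpiperidine-1-carboxylate F4. Ohira–Bestmann homologation (dimethyl (1-diazo-2-oxopropyl)phosphonate, K2CO3, MeOH, 0 °C) would give tert-butyl (R)-2-ethynylpiperidine-1-carboxylate F5. Lithiation with n-BuLi, oxidation of the acetylide with LiOOt-Bu to the same ynolate 4 and silylation with iPr3SiOTf would give 5.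

**Step 4.** Solvolytic loss of the silyl group from the vinylogous silyl ester in the protic reducing medium, or reductive ring cleavage, could destroy the cyclobutenone. The fallback sets out from 5 and rejoins at 8. Ketene itself, generated by pyrolysis of acetone and passed into a solution of 5 at 0–23 °C, should add in the same [2+2] sense and give 8 directly, with no chlorine to remove. It is kept in reserve only because of the handling of gaseous ketene.

**Step 6.** Electrophilic attack could occur at the other ortho carbon, which is para to the better donor (the ethoxy group), or twice. Electronic and steric preferences point in opposite directions here. The fallback does not force the selectivity but takes the isomer through its own line from 14 to 22.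
- Iodination beside the silyloxy carbon gives tert-butyl (R)-2-[2-ethoxy-4-hydroxy-5-iodo-6-(triisopropylsilyloxy)phenyl]piperidine-1-carboxylate F6.
- The carbonylative annulation of step 7 would give tert-butyl (R)-2-[7-ethoxy-4-oxo-2-phenyl-5-(triisopropylsilyloxy)-4H-chromen-6-yl]piperidine-1-carboxylate F7.
- The Boc-to-methyl exchange of step 8 would give (R)-7-ethoxy-6-(1-methylpiperidin-2-yl)-2-phenyl-5-(triisopropylsilyloxy)-4H-chromen-4-one F8.
- Fluoride would give (R)-7-ethoxy-5-hydroxy-6-(1-methylpiperidin-2-yl)-2-phenyl-4H-chromen-4-one F9.
- BBr3, now needed at 0–23 °C for the unchelated O7 ether, would give 22.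

**Step 7.** Direct alkynylation without CO uptake (followed by closure to a benzofuran), 5-exo closure of the ynone, or slow oxidative addition at the doubly flanked iodide could each intervene. The fallback sets out from 15 and rejoins at 19, and builds ring C by classical condensation chemistry without CO.
- Stille coupling with tributyl(1-ethoxyvinyl)stannane (PdCl2(PPh3)2, toluene, 90 °C) would give tert-butyl (R)-2-[2-ethoxy-3-(1-ethoxyethenyl)-4-hydroxy-6-(triisopropylsilyloxy)phenyl]piperidine-1-carboxylate F10.
- Hydrolysis on work-up with dilute HCl would give tert-butyl (R)-2-[3-acetyl-2-ethoxy-4-hydroxy-6-(triisopropylsilyloxy)phenyl]piperidine-1-carboxylate F11.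
- One-flask Baker–Venkataraman acylation (LiN(SiMe3)2, PhCOCl, THF, −78 → 23 °C) would give tert-butyl (R)-2-[2-ethoxy-4-hydroxy-3-(3-oxo-3-phenylpropanoyl)-6-(triisopropylsilyloxy)phenyl]piperidine-1-carboxylate F12.
- CF3CO2H in CH2Cl2 should then effect cyclodehydration and Boc cleavage together and give 19, which continues with the reductive methylation of step 8.

## Further compounds

F1 | step 5 | 3-(benzyloxy)cyclobut-2-en-1-one | O=C1C=C(OCc2ccccc2)C1
F2 | step 5 | tert-butyl (R)-2-[4-(benzyloxy)-2-hydroxy-6-(triisopropylsilyloxy)phenyl]piperidine-1-carboxylate | CC(C)(C)OC(=O)N1CCCC[C@@H]1c1c(O)cc(OCc2ccccc2)cc1O[Si](C(C)C)(C(C)C)C(C)C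
F3 | step 5 | tert-butyl (R)-2-[4-(benzyloxy)-2-ethoxy-6-(triisopropylsilyloxy)phenyl]piperidine-1-carboxylate | CC(C)(C)OC(=O)N1CCCC[C@@H]1c1c(OCC)cc(OCc2ccccc2)cc1O[Si](C(C)C)(C(C)C)C(C)C
F4 | step 2 | tert-butyl (R)-2-formylpiperidine-1-carboxylate | CC(C)(C)OC(=O)N1CCCC[C@@H]1C=O
F5 | step 2 | tert-butyl (R)-2-ethynylpiperidine-1-carboxylate | CC(C)(C)OC(=O)N1CCCC[C@@H]1C#C
F0 | step 4 | none | none
F6 | step 6 | tert-butyl (R)-2-[2-ethoxy-4-hydroxy-5-iodo-6-(triisopropylsilyloxy)phenyl]piperidine-1-carboxylate | CC(C)(C)OC(=O)N1CCCC[C@@H]1c1c(OCC)cc(O)c(I)c1O[Si](C(C)C)(C(C)C)C(C)C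
F7 | step 6 | tert-butyl (R)-2-[7-ethoxy-4-oxo-2-phenyl-5-(triisopropylsilyloxy)-4H-chromen-6-yl]piperidine-1-carboxylate | CC(C)(C)OC(=O)N1CCCC[C@@H]1c1c(OCC)cc2oc(-c3ccccc3)cc(=O)c2c1O[Si](C(C)C)(C(C)C)C(C)C
F8 | step 6 | (R)-7-ethoxy-6-(1-methylpiperidin-2-yl)-2-phenyl-5-(triisopropylsilyloxy)-4H-chromen-4-one | CN1CCCC[C@@H]1c1c(OCC)cc2oc(-c3ccccc3)cc(=O)c2c1O[Si](C(C)C)(C(C)C)C(C)C
F9 | step 6 | (R)-7-ethoxy-5-hydroxy-6-(1-methylpiperidin-2-yl)-2-phenyl-4H-chromen-4-one | CN1CCCC[C@@H]1c1c(OCC)cc2oc(-c3ccccc3)cc(=O)c2c1O
F10 | step 7 | tert-butyl (R)-2-[2-ethoxy-3-(1-ethoxyethenyl)-4-hydroxy-6-(triisopropylsilyloxy)phenyl]piperidine-1-carboxylate | CC(C)(C)OC(=O)N1CCCC[C@@H]1c1c(OCC)c(C(=C)OCC)c(O)cc1O[Si](C(C)C)(C(C)C)C(C)C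
F11 | step 7 | tert-butyl (R)-2-[3-acetyl-2-ethoxy-4-hydroxy-6-(triisopropylsilyloxy)phenyl]piperidine-1-carboxylate | CC(C)(C)OC(=O)N1CCCC[C@@H]1c1c(OCC)c(C(C)=O)c(O)cc1O[Si](C(C)C)(C(C)C)C(C)C
F12 | step 7 | tert-butyl (R)-2-[2-ethoxy-4-hydroxy-3-(3-oxo-3-phenylpropanoyl)-6-(triisopropylsilyloxy)phenyl]piperidine-1-carboxylate | CC(C)(C)OC(=O)N1CCCC[C@@H]1c1c(OCC)c(C(=O)CC(=O)c2ccccc2)c(O)cc1O[Si](C(C)C)(C(C)C)C(C)C
A1 | alternative 1 | 5-isopropoxy-3-methoxy-2-(1-methyl-1,4,5,6-tetrahydropyridin-2-yl)phenol | CN1CCCC=C1c1c(O)cc(OC(C)C)cc1OC
A2 | alternative 1 | 3-methoxy-5-(propan-2-yloxy)-2-(trimethylsilyl)phenyl trifluoromethanesulfonate | COc1cc(OC(C)C)cc(OS(=O)(=O)C(F)(F)F)c1[Si](C)(C)C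
A3 | alternative 1 | 1-methylpiperidin-2-one | CN1CCCCC1=O
A4 | alternative 1 | (R)-5-isopropoxy-3-methoxy-2-(1-methylpiperidin-2-yl)phenol | CN1CCCC[C@@H]1c1c(O)cc(OC(C)C)cc1OC
A5 | alternative 2 | (R)-5,7-dimethoxy-6-(1-methylpiperidin-2-yl)-2-phenyl-4H-chromen-4-one | CN1CCCC[C@@H]1c1c(OC)cc2oc(-c3ccccc3)cc(=O)c2c1OC
A6 | alternative 2 | (R)-2-iodo-3,5-dimethoxy-4-(1-methylpiperidin-2-yl)phenol | CN1CCCC[C@@H]1c1c(OC)cc(O)c(I)c1OC
A7 | alternative 3 | (R)-2-[4-(benzyloxy)-2,6-dimethoxyphenyl]-1-methylpiperidine | CN1CCCC[C@@H]1c1c(OC)cc(OCc2ccccc2)cc1OC
A8 | alternative 3 | O-benzoyl-N-{(4E)-5-[4-(benzyloxy)-2,6-dimethoxyphenyl]pent-4-en-1-yl}-N-methylhydroxylamine | CN(CCC/C=C/c1c(OC)cc(OCc2ccccc2)cc1OC)OC(=O)c1ccccc1
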